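The teal run held 80 mM of partner against 11 mM of substrate, yet its first product sank ever more slowly, reaching 20.3% at 60.0 s.

| flask | substrate | partner | remark | time |
|---|---|---|---|---|
| teal | 11 mM | 80 mM | run made earlier |  |
| red | 23 mM | 80 mM | run made earlier |  |
| violet | 20 mM | 32 mM | run made earlier |  |
| noon | 20 mM | 25.0 mM |  | 2.0 min |
| spring | 10 mM | 80.0 mM |  | 2.0 min |
| winter | 20 mM | 80.0 mM |  | 2.0 min |
| summer | 10 mM | 25.0 mM |  | 2.0 min |

| run | time / s | first product / % |
|---|---|---|
| teal | 10.0 | 35.7 |
| teal | 20.0 | 29.7 |
| teal | 40.0 | 22.9 |
| teal | 60.0 | 20.3 |
| red | 10.0 | 36.1 |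
| red | 20.0 | 32.9 |
| red | 40.0 | 29.0 |
| red | 60.0 | 27.7 |
| violet | 10.0 | 26.3 |
| violet | 12.0 | 27.7 |
| violet | 25.0 | 33.9 |
| violet | 60.0 | 34.3 |

(each reading ± 0.5 percentage points)

- the numbers in the tables scatter with a standard deviation of 0.5 percentage points

- ranking by amount of first product, in percent of the substrate charged, from high to low, at 2.0 min (noon / spring / winter / summer)
- the amount of first product, in percent of the substrate charged of the flask you put first, at 2.0 min
- the amount of first product, in percent of the substrate charged of the flask you put last, at 2.0 min

I counted turnovers. I supposed that substrate takes up partner step after step at one pace, so that with x additions per substrate on average, first product ends at x·exp(−x) of the substrate charged, highest at one turnover. I also supposed that partner leaks away by a side path, so that its charge pays for two amounts: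

x = partner charge / (substrate charge + side allowance)

Taking the last teal reading as an end value, on the falling side, I read x = 2.51. That makes the side allowance, the substrate-like amount that the leak costs, 20.8 mM. The red run then reckons to 1.82 turnovers and 29.5%, against 27.7% read. For the new flasks I reckoned:

summer: 0.810 turnovers, 36.0%
noon: 0.612 turnovers, 33.2%
winter: 1.96 turnovers, 27.6%
spring: 2.59 turnovers, 19.4%

The forecast gave summer > noon > winter > spring, the same order, with 33% and 18%, both lower than mine , and it read the levelling as “reversible steps reaching equilibrium within about a minute”.

The flasks gave summer > noon > winter > spring, with 35.0% in summer and 17.6% in spring.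

    substrate + partner → first product + by-product (k = 1.80 L mol⁻¹ s⁻¹)
    partner + first product → bis adduct + by-product (k = 1.90 L mol⁻¹ s⁻¹)
    partner + bis adduct → triple product + by-product (k = 2.90 L mol⁻¹ s⁻¹)
    partner → decomposed reagent (k = 0.0390 s⁻¹)

In summer, the half-life of substrate at the charged partner, 0.26 min, is shorter than the partner's own half-life by decomposition, 0.30 min. But after 2.00 min that flask holds 16.9 mM of decomposed reagent against 8.03 mM of by-product, out of 25.0 mM of partner, the limiting reagent, which is down to 0.10% of its charge, with substrate at 45.7%.

For the neighbour like spring but with 32 mM of partner, the allowance gives 1.04 turnovers and 36.8%. That flask gives 35.8%.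

The data are calculated with made-up constants, and the scatter is random.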